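**Retrosynthetic overview**
- The target is a linear tetramer A–O–B–O–C–O–D; the last step is global dealkylation (BBr3) of the octamethyl ethyl ether 20.
- The strategy rests on ring C, which carries oxygen on C1 (to ring B), C3, C4 (to ring D) and C5, with hydrogen on C2 and C6. C1/C2 come from the aryl ethynyl ether 9, C3 (the phenol carbon) is a ketene carbon, and C4/C5/C6 come from the 3-ethoxy-4-aryloxycyclobutenone 15. A cyclobutenone–ynol ether benzannulation forms the C2–C3 and C1–C6 bonds.
- Ynol ether 9 comes from the A–B phenol 5 by dichlorovinylation and elimination; 5 comes from an Ullmann coupling of 3 with benzyl-protected 1.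
- Cyclobutenone 15 comes from the (2+2) addition of the aryloxyketene derived from 10 to ethoxyacetylene 13.
- Rings A, B and D are purchased arenes; ring C is the only ring that is built.

Key step: step 9

Remark: the target has no stereocentre. Cyclobutenone 15 is used as the racemate, because its C4 centre becomes sp2 in the ring opening. Rings are lettered from the 2,4,6-trioxygenated end (A) to the 3,4,5-trioxygenated end (D), and ring C is numbered from the carbon that bears the oxygen to ring B.

**Route**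

Step 1
Reactants: 1 4-bromo-2,6-dimethoxyphenol
Product: 2 2-(benzyloxy)-5-bromo-1,3-dimethoxybenzene
Conditions: BnBr, K2CO3, DMF, rt
Reagents that add atoms: benzyl bromide, BrCc1ccccc1
Why: Williamson etherification of the phenoxide masks the hindered hydroxyl, so that the C–Br bond is the only coupling handle of 2 in the next step.

Step 2
Reactants: 2 2-(benzyloxy)-5-bromo-1,3-dimethoxybenzene, 3 2,4,6-trimethoxyphenol
Product: 4 2-(benzyloxy)-1,3-dimethoxy-5-(2,4,6-trimethoxyphenoxy)benzene
Conditions: CuI (10 mol %), picolinic acid (20 mol %), K3PO4, degassed DMSO, 90 °C, Ar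
Reagents that add atoms: none
Why: Ullmann diaryl ether synthesis, in which picolinic acid-ligated CuI is known to couple di-ortho-substituted phenols with aryl bromides whose C–Br carbon is flanked only by hydrogen, as in 2.

Step 3
Reactants: 4 2-(benzyloxy)-1,3-dimethoxy-5-(2,4,6-trimethoxyphenoxy)benzene
Product: 5 2,6-dimethoxy-4-(2,4,6-trimethoxyphenoxy)phenol
Conditions: H2 (1 atm), Pd/C, EtOAc–MeOH, rt
Reagents that add atoms: none
Why: catalytic hydrogenolysis cleaves only the benzylic C–O bond; the aryl methyl ethers and the diaryl ether are inert.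

Step 4
Reactants: 5 2,6-dimethoxy-4-(2,4,6-trimethoxyphenoxy)phenol
Product: 6 2-{[(E)-1,2-dichloroethenyl]oxy}-1,3-dimethoxy-5-(2,4,6-trimethoxyphenoxy)benzene
Conditions: Cl2C=CHCl, K2CO3, DMF, 70 °C
Reagents that add atoms: trichloroethylene, ClC=C(Cl)Cl
Why: known dichlorovinylation of phenols, in which base turns trichloroethylene into dichloroacetylene and anti addition of the phenoxide to it gives the (E)-1,2-dichlorovinyl ether.

Step 5
Reactants: 6 2-{[(E)-1,2-dichloroethenyl]oxy}-1,3-dimethoxy-5-(2,4,6-trimethoxyphenoxy)benzene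
Product: 9 2-(ethynyloxy)-1,3-dimethoxy-5-(2,4,6-trimethoxyphenoxy)benzene, via chloroethynyl aryl ether 7 (not isolated), via lithium aryloxyacetylide 8 (not isolated)
Conditions: n-BuLi (2.2 equiv), THF, −78 °C; then H2O, −78 → 0 °C; used at once
Reagents that add atoms: none
Why: ynol ether synthesis from a dichlorovinyl ether, in which the first equivalent of n-BuLi eliminates HCl to the chloroalkyne, the second effects chlorine–lithium exchange and water protonates the acetylide, while at −78 °C ortho-lithiation of the methoxyarenes should not compete.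

Step 6
Reactants: 10 3,4,5-trimethoxyphenol
Product: 11 (3,4,5-trimethoxyphenoxy)acetic acid
Conditions: ClCH2CO2H, aq NaOH, 100 °C, N2; then aq HCl
Reagents that add atoms: chloroacetic acid, OC(=O)CCl
Why: Williamson etherification of the sodium phenoxide with chloroacetate, the classical route to aryloxyacetic acids.

Step 7
Reactants: 11 (3,4,5-trimethoxyphenoxy)acetic acid
Product: 12 (3,4,5-trimethoxyphenoxy)acetyl chloride
Conditions: (COCl)2, DMF (cat.), CH2Cl2, 0 °C → rt; used crude
Reagents that add atoms: oxalyl chloride, O=C(Cl)C(=O)Cl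
Why: acid chloride formation through the chloroiminium salt from DMF and oxalyl chloride, which without a Lewis acid should not trigger Friedel–Crafts closure onto the electron-rich ring.

Step 8
Reactants: 12 (3,4,5-trimethoxyphenoxy)acetyl chloride, 13 ethoxyacetylene
Product: 15 racemic 3-ethoxy-4-(3,4,5-trimethoxyphenoxy)cyclobut-2-en-1-one, via aryloxyketene 14 (not isolated)
Conditions: 13 (3 equiv), Et3N (slow addition), Et2O, 0 °C → rt
Reagents that add atoms: none
Why: ketene–alkoxyalkyne (2+2) cycloaddition, in which Et3N dehydrochlorinates 12 to the aryloxyketene and the nucleophilic terminal carbon of ethoxyacetylene bonds to the ketene carbonyl carbon, so that OEt sits on C3 and OAr on C4; the C4 stereocentre forms without control (racemate) and is removed in step 9.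

Step 9
Reactants: 9 2-(ethynyloxy)-1,3-dimethoxy-5-(2,4,6-trimethoxyphenoxy)benzene, 15 racemic 3-ethoxy-4-(3,4,5-trimethoxyphenoxy)cyclobut-2-en-1-one
Product: 20 5-[2,6-dimethoxy-4-(2,4,6-trimethoxyphenoxy)phenoxy]-3-ethoxy-2-(3,4,5-trimethoxyphenoxy)phenol, via vinylketene 16 (not isolated), via vinylcyclobutenone 17 (not isolated), via dienylketene 18 (not isolated), via cyclohexadienone 19 (not isolated)
Conditions: PhMe, 80 °C then 110 °C, Ar (15 in slight excess)
Reagents that add atoms: none
Why: Thermal 4π-electrocyclic opening of 15, with the aryloxy group rotating outward, gives vinylketene 16, whose ketene C=C bond adds (2+2) to the electron-rich alkyne of 9 to give 17; a second 4π-opening to dienylketene 18, 6π-electrocyclisation to 19 and enolisation deliver phenol 20. The closest known reaction type is the Danheiser benzannulation of cyclobutenones with alkoxy- and siloxyalkynes, which gives resorcinol derivatives of this oxygenation pattern. Ring C is closed by the disrotatory 6π-electrocyclisation of 18, which re-forms the C3–C4 bond after the new C2–C3 and C1–C6 bonds are in place, and aromatisation follows. No stereocentre remains in 20, since the sp3 centres of 15, 17 and 19 are racemic and all become sp2. The selectivity needed is the regiochemistry of the ketene–alkyne addition, and the polarisation of the ynol ether secures it: the terminal carbon is the nucleophilic one and bonds to the ketene carbonyl carbon, so the ring B oxygen ends up meta to the new hydroxyl and para to the ring D oxygen. An aryl ethynyl ether has no sp3 C–H beta to oxygen, so the retro-ene loss of alkene that limits alkyl ynol ethers at these temperatures cannot occur.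

Step 10
Reactants: 20 5-[2,6-dimethoxy-4-(2,4,6-trimethoxyphenoxy)phenoxy]-3-ethoxy-2-(3,4,5-trimethoxyphenoxy)phenol
Product: 21 5-[2,6-dihydroxy-4-(2,4,6-trihydroxyphenoxy)phenoxy]-2-(3,4,5-trihydroxyphenoxy)benzene-1,3-diol
Conditions: BBr3 (excess), CH2Cl2, −78 °C → rt; then H2O, 0 °C; work-up under Ar
Reagents that add atoms: none
Why: Lewis acid-mediated dealkylation of aryl alkyl ethers, in which bromide attacks the sp3 carbon of each borane-complexed methyl or ethyl ether (eight OMe, one OEt), while the diaryl ether linkages offer no sp3 carbon and should survive.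

**Compound list**
1 | 4-bromo-2,6-dimethoxyphenol | COc1cc(Br)cc(OC)c1O | starting material
2 | 2-(benzyloxy)-5-bromo-1,3-dimethoxybenzene | COc1cc(Br)cc(OC)c1OCc1ccccc1 | intermediate
3 | 2,4,6-trimethoxyphenol | COc1cc(OC)c(O)c(OC)c1 | starting material
4 | 2-(benzyloxy)-1,3-dimethoxy-5-(2,4,6-trimethoxyphenoxy)benzene | COc1cc(OC)c(Oc2cc(OC)c(OCc3ccccc3)c(OC)c2)c(OC)c1 | intermediate
5 | 2,6-dimethoxy-4-(2,4,6-trimethoxyphenoxy)phenol | COc1cc(OC)c(Oc2cc(OC)c(O)c(OC)c2)c(OC)c1 | intermediate
6 | 2-{[(E)-1,2-dichloroethenyl]oxy}-1,3-dimethoxy-5-(2,4,6-trimethoxyphenoxy)benzene | Cl/C=C(/Cl)Oc1c(OC)cc(Oc2c(OC)cc(OC)cc2OC)cc1OC | intermediate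
7 | 2-[(chloroethynyl)oxy]-1,3-dimethoxy-5-(2,4,6-trimethoxyphenoxy)benzene (formed in the flask) | ClC#COc1c(OC)cc(Oc2c(OC)cc(OC)cc2OC)cc1OC | intermediate
8 | lithium 2-[2,6-dimethoxy-4-(2,4,6-trimethoxyphenoxy)phenoxy]acetylide (formed in the flask) | [Li]C#COc1c(OC)cc(Oc2c(OC)cc(OC)cc2OC)cc1OC | intermediate
9 | 2-(ethynyloxy)-1,3-dimethoxy-5-(2,4,6-trimethoxyphenoxy)benzene | C#COc1c(OC)cc(Oc2c(OC)cc(OC)cc2OC)cc1OC | intermediate
10 | 3,4,5-trimethoxyphenol | COc1cc(O)cc(OC)c1OC | starting material
11 | (3,4,5-trimethoxyphenoxy)acetic acid | OC(=O)COc1cc(OC)c(OC)c(OC)c1 | intermediate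
12 | (3,4,5-trimethoxyphenoxy)acetyl chloride | ClC(=O)COc1cc(OC)c(OC)c(OC)c1 | intermediate
13 | ethoxyacetylene | CCOC#C | starting material
14 | (3,4,5-trimethoxyphenoxy)ketene (formed in the flask) | O=C=COc1cc(OC)c(OC)c(OC)c1 | intermediate
15 | racemic 3-ethoxy-4-(3,4,5-trimethoxyphenoxy)cyclobut-2-en-1-one | CCOC1=CC(=O)C1Oc1cc(OC)c(OC)c(OC)c1 | intermediate
16 | (3Z)-3-ethoxy-4-(3,4,5-trimethoxyphenoxy)buta-1,3-dien-1-one (formed in the flask) | O=C=C/C(OCC)=C/Oc1cc(OC)c(OC)c(OC)c1 | intermediate
17 | racemic 3-[2,6-dimethoxy-4-(2,4,6-trimethoxyphenoxy)phenoxy]-4-[(Z)-1-ethoxy-2-(3,4,5-trimethoxyphenoxy)ethenyl]cyclobut-2-en-1-one (formed in the flask) | O=C1C=C(Oc2c(OC)cc(Oc3c(OC)cc(OC)cc3OC)cc2OC)C1/C(OCC)=C/Oc4cc(OC)c(OC)c(OC)c4 | intermediate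
18 | (3E,5Z)-3-[2,6-dimethoxy-4-(2,4,6-trimethoxyphenoxy)phenoxy]-5-ethoxy-6-(3,4,5-trimethoxyphenoxy)hexa-1,3,5-trien-1-one (formed in the flask) | O=C=C/C(Oc1c(OC)cc(Oc2c(OC)cc(OC)cc2OC)cc1OC)=C\C(OCC)=C\Oc1cc(OC)c(OC)c(OC)c1 | intermediate
19 | racemic 3-[2,6-dimethoxy-4-(2,4,6-trimethoxyphenoxy)phenoxy]-5-ethoxy-6-(3,4,5-trimethoxyphenoxy)cyclohexa-2,4-dien-1-one (formed in the flask) | O=C1C=C(Oc2c(OC)cc(Oc3c(OC)cc(OC)cc3OC)cc2OC)C=C(OCC)C1Oc4cc(OC)c(OC)c(OC)c4 | intermediate
20 | 5-[2,6-dimethoxy-4-(2,4,6-trimethoxyphenoxy)phenoxy]-3-ethoxy-2-(3,4,5-trimethoxyphenoxy)phenol | CCOc1cc(Oc2c(OC)cc(Oc3c(OC)cc(OC)cc3OC)cc2OC)cc(O)c1Oc1cc(OC)c(OC)c(OC)c1 | intermediate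
21 | 5-[2,6-dihydroxy-4-(2,4,6-trihydroxyphenoxy)phenoxy]-2-(3,4,5-trihydroxyphenoxy)benzene-1,3-diol (CNP0333502.0) | Oc1cc(O)c(Oc2cc(O)c(Oc3cc(O)c(Oc4cc(O)c(O)c(O)c4)c(O)c3)c(O)c2)c(O)c1 | target

**Step count and risks**
Total steps: 10. Longest linear sequence: 7 steps (steps 1, 2, 3, 4, 5, 9, 10 from compound 1); the cyclobutenone branch is 3 steps (6, 7, 8).

Steps most likely to fail:

1. Step 9 (benzannulation). Oligomerisation of the terminal aryl ynol ether, or self-reaction of the vinylketene, may outrun the ketene–alkyne addition. The product phenol may also be O-acylated by surplus vinylketene; brief K2CO3/MeOH treatment of the crude product would undo that. Fallback: the benzannulation is replaced by iterative diaryl ether coupling, setting out from phenol 5 and returning at target 21. Ullmann coupling of 5 with bromide 2 (CuI, picolinic acid, K3PO4, DMSO, 90 °C) should give 2-(benzyloxy)-5-[2,6-dimethoxy-4-(2,4,6-trimethoxyphenoxy)phenoxy]-1,3-dimethoxybenzene F1. Hydrogenolysis (H2, Pd/C) should give 4-[2,6-dimethoxy-4-(2,4,6-trimethoxyphenoxy)phenoxy]-2,6-dimethoxyphenol F2. A second Ullmann coupling under the same conditions, with commercial 5-bromo-1,2,3-trimethoxybenzene (COc1cc(Br)cc(OC)c1OC), should give 2-[3,5-dimethoxy-4-(3,4,5-trimethoxyphenoxy)phenoxy]-1,3-dimethoxy-5-(2,4,6-trimethoxyphenoxy)benzene F3. BBr3 in CH2Cl2 then cleaves its ten methyl ethers to 21.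

2. Step 5 (terminal ynol ether). The ynol ether may be lost by hydration or polymerisation during aqueous work-up and concentration, and over-lithiation of the methoxyarenes may occur if the temperature rises. Fallback: the alkyne is carried in a capped, storable form, setting out from dichlorovinyl ether 6 and returning at 9. After the same n-BuLi treatment, acetylide 8 is trapped with TIPSOTf to give 1,3-dimethoxy-5-(2,4,6-trimethoxyphenoxy)-2-{[(triisopropylsilyl)ethynyl]oxy}benzene F4, which can be chromatographed and stored. TBAF in THF at 0 °C releases 9 immediately before step 9.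

3. Step 2 (Ullmann coupling). Slow oxidative addition of the electron-rich bromide, together with oxidative degradation of the electron-rich, di-ortho-substituted phenol in hot base, may lead to reduction of the bromide instead of C–O bond formation. Fallback: the polarity of the aryl partner is reversed and the coupling is run at room temperature, setting out from bromide 2 and returning at 4. Bromine–lithium exchange (n-BuLi, THF, −78 °C), B(OiPr)3 and aqueous acid give [4-(benzyloxy)-3,5-dimethoxyphenyl]boronic acid F5. Chan–Lam coupling of F5 with phenol 3 (Cu(OAc)2, pyridine, 4 Å molecular sieves, CH2Cl2, air, rt) should give 4.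

**Further compounds**
F1 | step 9 | 2-(benzyloxy)-5-[2,6-dimethoxy-4-(2,4,6-trimethoxyphenoxy)phenoxy]-1,3-dimethoxybenzene | COc1cc(OC)c(Oc2cc(OC)c(Oc3cc(OC)c(OCc4ccccc4)c(OC)c3)c(OC)c2)c(OC)c1
F2 | step 9 | 4-[2,6-dimethoxy-4-(2,4,6-trimethoxyphenoxy)phenoxy]-2,6-dimethoxyphenol | COc1cc(OC)c(Oc2cc(OC)c(Oc3cc(OC)c(O)c(OC)c3)c(OC)c2)c(OC)c1
F3 | step 9 | 2-[3,5-dimethoxy-4-(3,4,5-trimethoxyphenoxy)phenoxy]-1,3-dimethoxy-5-(2,4,6-trimethoxyphenoxy)benzene | COc1cc(OC)c(Oc2cc(OC)c(Oc3cc(OC)c(Oc4cc(OC)c(OC)c(OC)c4)c(OC)c3)c(OC)c2)c(OC)c1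
F4 | step 5 | 1,3-dimethoxy-5-(2,4,6-trimethoxyphenoxy)-2-{[(triisopropylsilyl)ethynyl]oxy}benzene | CC(C)[Si](C#COc1c(OC)cc(Oc2c(OC)cc(OC)cc2OC)cc1OC)(C(C)C)C(C)C
F5 | step 2 | [4-(benzyloxy)-3,5-dimethoxyphenyl]boronic acid | COc1cc(B(O)O)cc(OC)c1OCc1ccccc1
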